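**Retrosynthetic overview**

- The strategy rests on the C2–C3 bond of the all-trans cyclobutane: C2 and C3 carry the CH2NHC(=O)pyrrolyl arms, C1 and C4 the 2-aminoimidazolyl rings. Every ring substituent is joined through a carbon that can stand at the carboxyl level, so an NH placed between C2 and C3 gives a pyrrolidine-2,3,4,5-tetracarboxylate.
- Target ⇒ bis(N-Boc-aminoimidazole) 22 ⇒ bis(bromomethyl ketone) 20 ⇒ diacid 17. The imidazoles at C1/C4 come from the tert-butyl esters.
- 17 ⇒ diamine 12 (the two homotopic CH2NH2 groups are acylated one after the other) ⇒ diazide ⇒ diol ⇒ the ethyl esters of cyclobutane tetraester 8.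
- 8 ⇒ all-trans pyrrolidine 6 by nitrogen deletion (isodiazene, then 1,4-biradical); 6 ⇒ epimerisation of the cycloadduct of a glyoxylate/glycine imine with di-tert-butyl fumarate.
- Ring order: pyrrolidine (step 2), cyclobutane (step 4), the two imidazoles (step 14); the pyrroles are bought.

Key step: step 4

Assumption: (S)-QUINAP with AgOAc is taken to give the (3R,4R) series; if the sense of induction is the opposite one, (R)-QUINAP is used with no other change.

**Route**

Step 1
Reactants: 1 glycine ethyl ester hydrochloride; 2 ethyl glyoxylate (freshly distilled from its toluene solution)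
Product: 3 ethyl N-[(E)-2-ethoxy-2-oxoethylidene]glycinate (used crude at once)
Conditions: Et3N (1.0 equiv), 4 Å molecular sieves, CH2Cl2, 0 °C → rt
Reagents that add atoms: none
Why: Imine condensation of the liberated primary amine with the highly electrophilic glyoxylate aldehyde, driven by removal of water; no stereocentre is formed.

Step 2
Reactants: 3 ethyl N-[(E)-2-ethoxy-2-oxoethylidene]glycinate; 4 di-tert-butyl fumarate
Product: 5 3,4-di-tert-butyl 2,5-diethyl (2R,3R,4R,5S)-pyrrolidine-2,3,4,5-tetracarboxylate (2,5-cis; 3,4-trans)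
Conditions: AgOAc (5 mol%), (S)-QUINAP (5.5 mol%), iPr2NEt (10 mol%), THF, −45 °C
Reagents that add atoms: none
Why: Asymmetric 1,3-dipolar cycloaddition catalysed by monovalent silver: the N,O-chelated W-shaped azomethine ylide adds suprafacially to the fumarate, so the 2,5-esters should emerge cis and the 3,4-esters trans, and the P,N-ligand on silver shields one ylide face, which decides which enantiotopic face of the fumarate bonds and so sets C3 and C4 (R,R).

Step 3
Reactants: 5 3,4-di-tert-butyl 2,5-diethyl (2R,3R,4R,5S)-pyrrolidine-2,3,4,5-tetracarboxylate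
Product: 6 3,4-di-tert-butyl 2,5-diethyl (2R,3R,4R,5R)-pyrrolidine-2,3,4,5-tetracarboxylate (all-trans)
Conditions: NaOEt (0.2 equiv), EtOH, 0 °C → rt
Reagents that add atoms: none
Why: Thermodynamic epimerisation through the ester enolate at C5, the α-amino ester carbon whose ester is cis to the C4 ester; relief of that cis-vicinal interaction should drive C5 from S to R and give the all-trans isomer, with ethoxide matching the ethyl esters.

Step 4
Reactants: 6 3,4-di-tert-butyl 2,5-diethyl (2R,3R,4R,5R)-pyrrolidine-2,3,4,5-tetracarboxylate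
Product: 8 1,2-di-tert-butyl 3,4-diethyl (1S,2S,3R,4R)-cyclobutane-1,2,3,4-tetracarboxylate (all-trans), via cyclic isodiazene 7 (not isolated)
Conditions: PhI(OH)OTs (2.5 equiv), H2NCO2NH4 (8 equiv), CF3CH2OH, 80 °C
Reagents that add atoms: none
Why: Ammonia released from the carbamate is oxidised by PhI(OH)OTs to an electrophilic iodonitrene that aminates the ring nitrogen of 6 and, with the second equivalent of oxidant, takes it to isodiazene 7, which loses N2 by C–N homolysis to a singlet 1,4-biradical whose termini are the ester-stabilised carbons that were C2 and C5. The closest known reaction type is the hypervalent-iodine/ammonium carbamate contraction of 2,5-disubstituted pyrrolidines to cyclobutanes, a variant of 1,1-diazene nitrogen extrusion. The four-membered ring closes by direct radical–radical recombination of the 1,4-biradical, forming the C3–C4 bond of 8 (the C2–C3 bond of the target). The two new stereocentres, C3 and C4 of 8, should form with retention of the C2/C5 configuration of 6, because the biradical is held in a gauche arrangement by the former C3–C4 backbone and couples faster than its bonds rotate; C1 and C2 of 8 are not touched. The step needs coupling to outrun β-scission of the central C–C bond (which would give two molecules of tert-butyl ethyl fumarate) and needs stereoretention; the singlet spin state and the short tether serve the first, and since the all-trans tetraester is the thermodynamic isomer a partial stereochemical leak at the ester-bearing carbons can be corrected by NaOEt/EtOH equilibration.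

Step 5
Reactants: 8 1,2-di-tert-butyl 3,4-diethyl (1S,2S,3R,4R)-cyclobutane-1,2,3,4-tetracarboxylate
Product: 9 di-tert-butyl (1S,2S,3R,4R)-3,4-bis(hydroxymethyl)cyclobutane-1,2-dicarboxylate
Conditions: LiBH4 (3 equiv), THF, 0 °C → rt
Reagents that add atoms: none
Why: Chemoselective borohydride reduction: the unhindered ethyl esters should be reduced well before the tert-butyl esters, and the trans arrangement of every vicinal pair disfavours lactonisation; no stereocentre is touched.

Step 6
Reactants: 9 di-tert-butyl (1S,2S,3R,4R)-3,4-bis(hydroxymethyl)cyclobutane-1,2-dicarboxylate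
Product: 10 di-tert-butyl (1S,2S,3R,4R)-3,4-bis[(methanesulfonyloxy)methyl]cyclobutane-1,2-dicarboxylate
Conditions: MsCl, Et3N, CH2Cl2, 0 °C
Reagents that add atoms: methanesulfonyl chloride, CS(=O)(=O)Cl
Why: O-Sulfonylation of two primary alcohols; the trans-fused tetrahydrofuran that cyclisation would give is too strained to form.

Step 7
Reactants: 10 di-tert-butyl (1S,2S,3R,4R)-3,4-bis[(methanesulfonyloxy)methyl]cyclobutane-1,2-dicarboxylate
Product: 11 di-tert-butyl (1S,2S,3R,4R)-3,4-bis(azidomethyl)cyclobutane-1,2-dicarboxylate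
Conditions: NaN3, DMF, 60 °C
Reagents that add atoms: sodium azide, [Na+].[N-]=[N+]=[N-]
Why: Twofold SN2 displacement at primary cyclobutylmethyl mesylates by azide; the ring stereocentres are not involved.

Step 8
Reactants: 11 di-tert-butyl (1S,2S,3R,4R)-3,4-bis(azidomethyl)cyclobutane-1,2-dicarboxylate
Product: 12 di-tert-butyl (1S,2S,3R,4R)-3,4-bis(aminomethyl)cyclobutane-1,2-dicarboxylate
Conditions: H2 (1 atm), 10% Pd/C, EtOH, rt
Reagents that add atoms: none
Why: Catalytic hydrogenation of alkyl azides to primary amines with loss of N2, done before any aryl bromide is present; tert-butyl esters trans to the new amines should not lactamise.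

Step 9
Reactants: 12 di-tert-butyl (1S,2S,3R,4R)-3,4-bis(aminomethyl)cyclobutane-1,2-dicarboxylate; 13 4-bromo-2-(trichloroacetyl)pyrrole
Product: 14 di-tert-butyl all-trans 3-(aminomethyl)-4-{[(4-bromo-1H-pyrrole-2-carbonyl)amino]methyl}cyclobutane-1,2-dicarboxylate (ring configuration as in 12)
Conditions: 13 (0.9 equiv, slow addition), Et3N, MeCN, 0 °C → rt; unreacted 12 recovered and recycled
Reagents that add atoms: none
Why: Haloform-type N-acylation in which the trichloromethyl ketone transfers its acyl group and releases CHCl3; the two amines of 12 are homotopic (C2 axis), so only one mono-amide can form, and sub-stoichiometric slow addition should limit double acylation.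

Step 10
Reactants: 14 mono-amide amine; 15 2-(trichloroacetyl)pyrrole
Product: 16 di-tert-butyl all-trans 3-{[(4-bromo-1H-pyrrole-2-carbonyl)amino]methyl}-4-{[(1H-pyrrole-2-carbonyl)amino]methyl}cyclobutane-1,2-dicarboxylate
Conditions: 15 (1.2 equiv), Et3N, MeCN, rt
Reagents that add atoms: none
Why: The same haloform-type acylation on the remaining primary amine, which differentiates the two arms.

Step 11
Reactants: 16 bis-amide di-tert-butyl ester
Product: 17 all-trans 3-{[(4-bromo-1H-pyrrole-2-carbonyl)amino]methyl}-4-{[(1H-pyrrole-2-carbonyl)amino]methyl}cyclobutane-1,2-dicarboxylic acid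
Conditions: TFA/CH2Cl2 (1:3), 0 °C → rt
Reagents that add atoms: none
Why: Acidolysis of the tert-butyl esters with loss of isobutene; the acyl-deactivated pyrroles, the secondary amides and the aryl bromide should be stable to TFA.

Step 12
Reactants: 17 bis-amide dicarboxylic acid
Product: 19 all-trans 1,2-bis(diazoacetyl)cyclobutane carrying the two pyrrole amide arms of 17, via bis(isobutoxycarbonyl) mixed anhydride 18 (not isolated)
Conditions: iBuOCOCl, N-methylmorpholine, THF, −15 °C; then CH2N2, Et2O, −15 °C → rt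
Reagents that add atoms: diazomethane, C=[N+]=[N-]
Why: Mixed carbonic anhydride activation followed by C-acylation of diazomethane (the first stage of an Arndt–Eistert sequence), mild enough for pyrrole and amide N–H; the trans-1,2-diacid cannot close to a cyclic anhydride.

Step 13
Reactants: 19 bis(diazoketone)
Product: 20 all-trans 1,2-bis(bromoacetyl)cyclobutane carrying the two pyrrole amide arms
Conditions: 48% aq HBr, THF, 0 °C
Reagents that add atoms: hydrogen bromide, Br
Why: Hydrobromination of the α-diazoketone (C-protonation, then bromide displaces N2) places bromine only on the terminal carbon, with no halogenation at the ring methine or on the pyrroles.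

Step 14
Reactants: 20 bis(bromomethyl ketone); 21 N-Boc-guanidine
Product: 22 all-trans cyclobutane with 2-amino-1-(tert-butoxycarbonyl)imidazol-4-yl groups at C1 and C4 and the two pyrrole amide arms at C2 and C3
Conditions: 21 (8 equiv), DMF, rt
Reagents that add atoms: none
Why: Cyclocondensation of an α-bromoketone with an N-acylguanidine (N-alkylation, ring closure onto the ketone, dehydration) builds each 2-aminoimidazole; Boc is expected on the ring nitrogen remote from the cyclobutane, and any other Boc position would give the same product in step 15.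

Step 15
Reactants: 22 bis(N-Boc-2-aminoimidazole)
Product: 23 desbromosceptrine (free base)
Conditions: TFA/CH2Cl2 (1:3), 0 °C → rt; then NaHCO3 work-up
Reagents that add atoms: none
Why: Acidolytic cleavage of the two imidazole N-Boc carbamates (loss of isobutene and CO2) releases both 2-aminoimidazoles; the four ring stereocentres set in steps 2–4 are unchanged.

**Compound list**

1 | glycine ethyl ester hydrochloride | CCOC(=O)CN.Cl | starting material
2 | ethyl glyoxylate | CCOC(=O)C=O | starting material
3 | ethyl N-[(E)-2-ethoxy-2-oxoethylidene]glycinate | CCOC(=O)/C=N/CC(=O)OCC | intermediate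
4 | di-tert-butyl fumarate | CC(C)(C)OC(=O)/C=C/C(=O)OC(C)(C)C | starting material
5 | 3,4-di-tert-butyl 2,5-diethyl (2R,3R,4R,5S)-pyrrolidine-2,3,4,5-tetracarboxylate | CC(C)(C)OC(=O)[C@H]1[C@H](C(=O)OCC)N[C@H](C(=O)OCC)[C@@H]1C(=O)OC(C)(C)C | intermediate
6 | 3,4-di-tert-butyl 2,5-diethyl (2R,3R,4R,5R)-pyrrolidine-2,3,4,5-tetracarboxylate (all-trans) | CC(C)(C)OC(=O)[C@H]1[C@H](C(=O)OCC)N[C@@H](C(=O)OCC)[C@@H]1C(=O)OC(C)(C)C | intermediate
7 | cyclic isodiazene (1,1-diazene) of 6, ring N+=N− | CC(C)(C)OC(=O)[C@H]1[C@H](C(=O)OCC)[N+](=[N-])[C@@H](C(=O)OCC)[C@@H]1C(=O)OC(C)(C)C | intermediate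
8 | 1,2-di-tert-butyl 3,4-diethyl (1S,2S,3R,4R)-cyclobutane-1,2,3,4-tetracarboxylate (all-trans) | CC(C)(C)OC(=O)[C@H]1[C@H](C(=O)OCC)[C@@H](C(=O)OCC)[C@@H]1C(=O)OC(C)(C)C | intermediate
9 | di-tert-butyl (1S,2S,3R,4R)-3,4-bis(hydroxymethyl)cyclobutane-1,2-dicarboxylate | CC(C)(C)OC(=O)[C@H]1[C@H](CO)[C@@H](CO)[C@@H]1C(=O)OC(C)(C)C | intermediate
10 | di-tert-butyl (1S,2S,3R,4R)-3,4-bis[(methanesulfonyloxy)methyl]cyclobutane-1,2-dicarboxylate | CC(C)(C)OC(=O)[C@H]1[C@H](COS(C)(=O)=O)[C@@H](COS(C)(=O)=O)[C@@H]1C(=O)OC(C)(C)C | intermediate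
11 | di-tert-butyl (1S,2S,3R,4R)-3,4-bis(azidomethyl)cyclobutane-1,2-dicarboxylate | CC(C)(C)OC(=O)[C@H]1[C@H](CN=[N+]=[N-])[C@@H](CN=[N+]=[N-])[C@@H]1C(=O)OC(C)(C)C | intermediate
12 | di-tert-butyl (1S,2S,3R,4R)-3,4-bis(aminomethyl)cyclobutane-1,2-dicarboxylate | CC(C)(C)OC(=O)[C@H]1[C@H](CN)[C@@H](CN)[C@@H]1C(=O)OC(C)(C)C | intermediate
13 | 4-bromo-2-(trichloroacetyl)pyrrole | O=C(c1cc(Br)c[nH]1)C(Cl)(Cl)Cl | starting material
14 | all-trans mono-amide amine (4-bromopyrrole-2-carboxamide on one arm, free CH2NH2 on the other) | CC(C)(C)OC(=O)[C@H]1[C@H](CN)[C@@H](CNC(=O)c2cc(Br)c[nH]2)[C@@H]1C(=O)OC(C)(C)C | intermediate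
15 | 2-(trichloroacetyl)pyrrole | O=C(c1ccc[nH]1)C(Cl)(Cl)Cl | starting material
16 | all-trans bis-amide di-tert-butyl ester | CC(C)(C)OC(=O)[C@H]1[C@H](CNC(=O)c2ccc[nH]2)[C@@H](CNC(=O)c2cc(Br)c[nH]2)[C@@H]1C(=O)OC(C)(C)C | intermediate
17 | all-trans bis-amide dicarboxylic acid | OC(=O)[C@H]1[C@H](CNC(=O)c2ccc[nH]2)[C@@H](CNC(=O)c2cc(Br)c[nH]2)[C@@H]1C(=O)O | intermediate
18 | bis(isobutoxycarbonyl) mixed anhydride of 17 | CC(C)COC(=O)OC(=O)[C@H]1[C@H](CNC(=O)c2ccc[nH]2)[C@@H](CNC(=O)c2cc(Br)c[nH]2)[C@@H]1C(=O)OC(=O)OCC(C)C | intermediate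
19 | all-trans bis(diazoacetyl) bis-amide | [N-]=[N+]=CC(=O)[C@H]1[C@H](CNC(=O)c2ccc[nH]2)[C@@H](CNC(=O)c2cc(Br)c[nH]2)[C@@H]1C(=O)C=[N+]=[N-] | intermediate
20 | all-trans bis(bromoacetyl) bis-amide | BrCC(=O)[C@H]1[C@H](CNC(=O)c2ccc[nH]2)[C@@H](CNC(=O)c2cc(Br)c[nH]2)[C@@H]1C(=O)CBr | intermediate
21 | N-Boc-guanidine (tert-butyl carbamimidoylcarbamate) | CC(C)(C)OC(=O)NC(N)=N | starting material
22 | all-trans bis[2-amino-1-(tert-butoxycarbonyl)imidazol-4-yl] bis-amide | CC(C)(C)OC(=O)n1cc(nc1N)[C@H]1[C@H](CNC(=O)c2ccc[nH]2)[C@@H](CNC(=O)c2cc(Br)c[nH]2)[C@@H]1c1cn(C(=O)OC(C)(C)C)c(N)n1 | intermediate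
23 | desbromosceptrine: all-trans cyclobutane, C1 and C4 (both S) bearing 2-amino-1H-imidazol-5-yl, C2 (R) bearing CH2NHC(=O)(1H-pyrrol-2-yl), C3 (R) bearing CH2NHC(=O)(4-bromo-1H-pyrrol-2-yl) | Nc1ncc([C@H]2[C@H](CNC(=O)c3ccc[nH]3)[C@@H](CNC(=O)c3cc(Br)c[nH]3)[C@@H]2c2cnc(N)[nH]2)[nH]1 | target

**Summary**

Total step count: 15. Longest linear sequence: 15 steps (1 and 2 to 23); all other inputs are commercial.

Steps most likely to fail:

1. Step 4. The ring nitrogen is flanked by two esters, so its amination may be slower than unproductive consumption of the oxidant, and the biradical may fragment into two alkenes instead of coupling. The fallback sets out from 6 and comes back at 8, and builds the N–N bond by nitrosation instead of nitrene transfer. tBuONO in CH2Cl2 (or NaNO2/AcOH) converts 6 into the N-nitrosopyrrolidine F1. Zn/AcOH at 0 °C reduces it to the N-aminopyrrolidine F2. PhI(OAc)2 in CH2Cl2 at −20 °C → rt oxidises F2 to isodiazene 7, which loses N2 to give 8.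

2. Step 2. Facial discrimination may be weak, because the ylide carries an ester at each terminus and can chelate silver through either, and turnover of this doubly stabilised ylide may be low. The fallback sets out from 3 and 4 and comes back at 6. The cycloaddition is run without a chiral ligand (AgOAc, PPh3, Et3N, toluene) to give the racemic cycloadduct F3. NaOEt/EtOH as in step 3 gives the racemic all-trans pyrrolidine F4. Fractional crystallisation with (1S)-(+)-10-camphorsulfonic acid gives the camphorsulfonate salt F5 of the (2R,3R,4R,5R) amine, taken from crystals or mother liquor, whichever carries it. NaHCO3 then frees 6.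

3. Step 3. Epimerisation at C5 may be incomplete, or the ring may open by retro-aza-Michael elimination from the C4 enolate. The fallback sets out from 5 and comes back at 8. Compound 5 is contracted directly under the conditions of step 4, through the cis-configured isodiazene F6, to the cyclobutane tetraester F7, in which one ethyl ester is cis to both neighbours. NaOEt/EtOH then epimerises that one centre to give 8; the carbocycle has no β-leaving group, so ring opening is not possible there.

**Further compounds**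

F1 | step 4 | 3,4-di-tert-butyl 2,5-diethyl (2R,3R,4R,5R)-1-nitrosopyrrolidine-2,3,4,5-tetracarboxylate | CC(C)(C)OC(=O)[C@H]1[C@H](C(=O)OCC)N(N=O)[C@@H](C(=O)OCC)[C@@H]1C(=O)OC(C)(C)C
F2 | step 4 | 3,4-di-tert-butyl 2,5-diethyl (2R,3R,4R,5R)-1-aminopyrrolidine-2,3,4,5-tetracarboxylate | CC(C)(C)OC(=O)[C@H]1[C@H](C(=O)OCC)N(N)[C@@H](C(=O)OCC)[C@@H]1C(=O)OC(C)(C)C
F3 | step 2 | racemic 2,5-cis-3,4-trans cycloadduct (5 and its enantiomer, 1:1) | CC(C)(C)OC(=O)[C@H]1[C@H](C(=O)OCC)N[C@H](C(=O)OCC)[C@@H]1C(=O)OC(C)(C)C.CC(C)(C)OC(=O)[C@@H]1[C@@H](C(=O)OCC)N[C@@H](C(=O)OCC)[C@H]1C(=O)OC(C)(C)C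
F4 | step 2 | racemic all-trans pyrrolidine (6 and its enantiomer, 1:1) | CC(C)(C)OC(=O)[C@H]1[C@H](C(=O)OCC)N[C@@H](C(=O)OCC)[C@@H]1C(=O)OC(C)(C)C.CC(C)(C)OC(=O)[C@@H]1[C@@H](C(=O)OCC)N[C@H](C(=O)OCC)[C@H]1C(=O)OC(C)(C)C
F5 | step 2 | (1S)-10-camphorsulfonate salt of 6 | CC(C)(C)OC(=O)[C@H]1[C@H](C(=O)OCC)N[C@@H](C(=O)OCC)[C@@H]1C(=O)OC(C)(C)C.CC1([C@@H]2CC[C@]1(C(=O)C2)CS(=O)(=O)O)C
F6 | step 3 | cyclic isodiazene of 5 (2,5-cis) | CC(C)(C)OC(=O)[C@H]1[C@H](C(=O)OCC)[N+](=[N-])[C@H](C(=O)OCC)[C@@H]1C(=O)OC(C)(C)C
F7 | step 3 | 1,2-di-tert-butyl 3,4-diethyl cyclobutane-1,2,3,4-tetracarboxylate, epimer of 8 at one ethyl ester carbon (that ester cis to both neighbours) | CC(C)(C)OC(=O)[C@H]1[C@H](C(=O)OCC)[C@H](C(=O)OCC)[C@@H]1C(=O)OC(C)(C)C
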